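**Retrosynthetic overview**
1. Target 11 ← hydrogenolysis of two aryl benzyl ethers (10) ← chelation-controlled reduction of the aryl ketone in keto lactone 9.
2. 9 ← formal [3+2] annulation of α-keto acid 4 with aryl vinyl ketone 7: the ring O–CH2 bond by oxa-Michael addition and the bond from the ring CH to the fully substituted carbinol carbon by intramolecular aldol addition. The lactone, the only ring, forms in this step.
3. Enabling feature: O1–C2(=O)–C3(OH) of the lactone is an α-keto acid (carboxylate O as nucleophile, keto carbon as electrophile). With the exocyclic benzylic carbon at ketone level, ring C5H2 and C4H are the β- and α-carbons of an aryl vinyl ketone.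
4. 4 (hydantoin condensation, hydrolysis) and 7 (vinyl Grignard addition, oxidation) both come from O-benzylvanillin 1.

Key step: step 5

Assumption: one of the two pseudoenantiomeric squaramides (quinidine- or quinine-derived) is taken to give the (S)-configured tertiary carbinol in step 5; which one is not assigned in advance. Acid 4 is drawn as the keto acid although it rests largely as its enol.

**Step 1**
Reactants: 1 4-(benzyloxy)-3-methoxybenzaldehyde; 2 hydantoin (imidazolidine-2,4-dione)
Product: 3 (Z)-5-[4-(benzyloxy)-3-methoxybenzylidene]imidazolidine-2,4-dione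
Conditions: NH4OAc (cat.), AcOH, reflux
Reagents that add atoms: none
Why: Knoevenagel-type condensation of the acidic CH2 of hydantoin with a non-enolisable aldehyde should give the conjugated (Z)-alkene under thermodynamic control; no stereocentre is formed.

**Step 2**
Reactants: 3 (Z)-5-[4-(benzyloxy)-3-methoxybenzylidene]imidazolidine-2,4-dione
Product: 4 3-[4-(benzyloxy)-3-methoxyphenyl]-2-oxopropanoic acid
Conditions: 20% aq. NaOH, reflux, N2; then HCl, 0 °C, pH 1
Reagents that add atoms: water, O
Why: alkaline hydrolysis of a 5-arylidenehydantoin (opening of the ureide and hydrolysis of the enamide) is the classical hydantoin route to arylpyruvic acids, and the benzyl ether is stable to hydroxide.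

**Step 3**
Reactants: 1 4-(benzyloxy)-3-methoxybenzaldehyde; 5 vinylmagnesium bromide
Product: 6 rac-1-[4-(benzyloxy)-3-methoxyphenyl]prop-2-en-1-ol
Conditions: THF, 0 °C; sat. aq. NH4Cl
Reagents that add atoms: none
Why: Grignard 1,2-addition to an aldehyde; the carbinol centre is formed racemic and is erased in step 4.

**Step 4**
Reactants: 6 rac-1-[4-(benzyloxy)-3-methoxyphenyl]prop-2-en-1-ol
Product: 7 1-[4-(benzyloxy)-3-methoxyphenyl]prop-2-en-1-one
Conditions: activated MnO2 (excess), CH2Cl2, rt; filtered and used at once as a solution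
Reagents that add atoms: none
Why: MnO2 oxidation of an allylic and benzylic alcohol should give the enone without touching the alkene or the benzyl ether.

**Step 5**
Reactants: 4 3-[4-(benzyloxy)-3-methoxyphenyl]-2-oxopropanoic acid; 7 1-[4-(benzyloxy)-3-methoxyphenyl]prop-2-en-1-one
Product: 9 (3S,4S)-4-[4-(benzyloxy)-3-methoxybenzoyl]-3-{[4-(benzyloxy)-3-methoxyphenyl]methyl}-3-hydroxyoxolan-2-one, via β-acyloxy ketone 8 (not isolated)
Conditions: squaramide from 9-amino-9-deoxy-epi-quinidine or 9-amino-9-deoxy-epi-quinine and 3,5-bis(trifluoromethyl)aniline (10 mol%, pseudoenantiomer chosen for the 3S configuration of 9), CH2Cl2 (0.05 M), −20 °C → rt; 7 (1.1 equiv) added over 6 h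
Reagents that add atoms: none
Why: Proposed new method: the quinuclidinium carboxylate of 4 adds through oxygen to the CH2 terminus of enone 7 (oxa-Michael addition), and the catalyst-bound ketone enolate of the β-acyloxy ketone 8 then attacks the neighbouring keto carbon of its own α-keto ester (intramolecular aldol addition), a formal [3+2] annulation whose closest known relatives are amine-catalysed oxa-Michael/aldol domino reactions of enones and the direct aldol addition of aryl ketones to α-keto esters under tertiary amine–squaramide catalysis. The lactone, the only ring, closes in the C–C bond-forming event as a 5-(enolexo)-exo-trig closure, whereas loss of carboxylate from the product would be the reverse of a 5-endo closure, so the ring once formed is kinetically protected. The tertiary carbinol carbon is set (S) under catalyst control, the squaramide N–H pair holding the 1,2-dicarbonyl unit and the ammonium ion the Z-enolate so that one face of the ketone is open. The aroyl-bearing carbon is set under thermodynamic control: it stays enolisable under the amine, and both epimers should drain into the (3S,4S) isomer, in which aroyl is trans to benzyl and hydrogen-bonded to the cis tertiary hydroxyl. The step needs O- before C-alkylation of 4 and aldol closure before β-elimination or intermolecular C–C bond formation at the enolisable benzylic CH2; with substoichiometric base the carboxylate is the only anionic site of 4, slow addition keeps free 7 low, and dilution favours the intramolecular five-membered closure onto a 1,2-dicarbonyl carbon over the bimolecular alternatives.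

**Step 6**
Reactants: 9 (3S,4S)-4-[4-(benzyloxy)-3-methoxybenzoyl]-3-{[4-(benzyloxy)-3-methoxyphenyl]methyl}-3-hydroxyoxolan-2-one
Product: 10 (3S,4R)-3-{[4-(benzyloxy)-3-methoxyphenyl]methyl}-4-{(R)-[4-(benzyloxy)-3-methoxyphenyl](hydroxy)methyl}-3-hydroxyoxolan-2-one
Conditions: Zn(BH4)2 (1.5 equiv), Et2O–THF, −30 °C; sat. aq. NH4Cl
Reagents that add atoms: none
Why: chelation-controlled hydride reduction of a β-hydroxy ketone: zinc bridges the tertiary hydroxyl and the ketone oxygen, which are cis on the lactone, and hydride should enter from the open face past the ring C–H and away from the ring CH2, giving the (R)-carbinol, while the lactone is not reduced at this temperature.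

**Step 7**
Reactants: 10 (3S,4R)-3-{[4-(benzyloxy)-3-methoxyphenyl]methyl}-4-{(R)-[4-(benzyloxy)-3-methoxyphenyl](hydroxy)methyl}-3-hydroxyoxolan-2-one
Product: 11 (3S,4R)-3-hydroxy-4-[(R)-hydroxy(4-hydroxy-3-methoxyphenyl)methyl]-3-[(4-hydroxy-3-methoxyphenyl)methyl]oxolan-2-one
Conditions: H2 (1 atm), 10% Pd/C, EtOAc, rt, stopped at full conversion
Reagents that add atoms: none
Why: hydrogenolysis of aryl benzyl ethers over Pd/C under neutral conditions should be much faster than cleavage of the secondary benzylic C–OH, and no stereocentre is touched.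

**Compound list**
1 | 4-(benzyloxy)-3-methoxybenzaldehyde | O=Cc1ccc(OCc2ccccc2)c(OC)c1 | starting material
2 | hydantoin | O=C1CNC(=O)N1 | starting material
3 | (Z)-5-[4-(benzyloxy)-3-methoxybenzylidene]imidazolidine-2,4-dione | O=C1NC(=O)N/C1=C\c1ccc(OCc2ccccc2)c(OC)c1 | intermediate
4 | 3-[4-(benzyloxy)-3-methoxyphenyl]-2-oxopropanoic acid | O=C(O)C(=O)Cc1ccc(OCc2ccccc2)c(OC)c1 | intermediate
5 | vinylmagnesium bromide | C=C[Mg]Br | starting material
6 | rac-1-[4-(benzyloxy)-3-methoxyphenyl]prop-2-en-1-ol | C=CC(O)c1ccc(OCc2ccccc2)c(OC)c1 | intermediate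
7 | 1-[4-(benzyloxy)-3-methoxyphenyl]prop-2-en-1-one | C=CC(=O)c1ccc(OCc2ccccc2)c(OC)c1 | intermediate
8 | 3-[4-(benzyloxy)-3-methoxyphenyl]-3-oxopropyl 3-[4-(benzyloxy)-3-methoxyphenyl]-2-oxopropanoate (not isolated) | O=C(CCOC(=O)C(=O)Cc1ccc(OCc2ccccc2)c(OC)c1)c1ccc(OCc2ccccc2)c(OC)c1 | intermediate
9 | (3S,4S)-4-[4-(benzyloxy)-3-methoxybenzoyl]-3-{[4-(benzyloxy)-3-methoxyphenyl]methyl}-3-hydroxyoxolan-2-one | COc1cc(C[C@@]2(O)C(=O)OC[C@@H]2C(=O)c2ccc(OCc3ccccc3)c(OC)c2)ccc1OCc1ccccc1 | intermediate
10 | (3S,4R)-3-{[4-(benzyloxy)-3-methoxyphenyl]methyl}-4-{(R)-[4-(benzyloxy)-3-methoxyphenyl](hydroxy)methyl}-3-hydroxyoxolan-2-one | COc1cc(C[C@@]2(O)C(=O)OC[C@@H]2[C@@H](O)c2ccc(OCc3ccccc3)c(OC)c2)ccc1OCc1ccccc1 | intermediate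
11 | (3S,4R)-3-hydroxy-4-[(R)-hydroxy(4-hydroxy-3-methoxyphenyl)methyl]-3-[(4-hydroxy-3-methoxyphenyl)methyl]oxolan-2-one | COc1cc(C[C@@]2(O)C(=O)OC[C@@H]2[C@@H](O)c2ccc(O)c(OC)c2)ccc1O | target

**Step count and risks**
Total steps: 7. Longest linear sequence: 5 (steps 1, 2, 5, 6, 7 or steps 3, 4, 5, 6, 7).

Step 5 (proposed new method). What may go wrong: Michael addition through the benzylic carbon of the enol form of 4 instead of through the carboxylate oxygen; loss of the carboxylate from the enolate faster than ring closure; self-aldol condensation of the keto acid; weak enantiofacial discrimination. Fallback by known chemistry, setting out from 6 and 4 and returning at 9: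
- Hydroboration–oxidation of 6 (9-BBN; NaOH/H2O2) gives 1-[4-(benzyloxy)-3-methoxyphenyl]propane-1,3-diol F1.
- MnO2 oxidises only the benzylic hydroxyl, giving 1-[4-(benzyloxy)-3-methoxyphenyl]-3-hydroxypropan-1-one F2.
- TMSOTf/Et3N silylates the hydroxyl and the ketone, giving the (Z)-bis(trimethylsilyl) enol ether F3.
- Acid 4 is esterified (MeI, DBU, DMF) to methyl 3-[4-(benzyloxy)-3-methoxyphenyl]-2-oxopropanoate F4.
- A Mukaiyama aldol addition of F3 to F4, catalysed by a Cu(II)–tert-butyl-bis(oxazoline) triflate complex that binds the α-keto ester through both carbonyls (ligand enantiomer chosen for the (S)-carbinol), gives the silylated adduct methyl (2S)-2-{[4-(benzyloxy)-3-methoxyphenyl]methyl}-4-[4-(benzyloxy)-3-methoxyphenyl]-4-oxo-2-(trimethylsilyloxy)-3-[(trimethylsilyloxy)methyl]butanoate F5.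
- Aqueous HCl in THF removes both silyl groups, the primary alcohol lactonises onto the methyl ester, and a trace of Et3N equilibrates the aroyl-bearing carbon, which rejoins the route at 9.

Step 6. What may go wrong: reduction through a non-chelated conformer with attack on the other ketone face; hydride attack on the α-hydroxy lactone; acyl migration of the lactone to the new alkoxide. Fallback from 9 to 10: catalyst-controlled asymmetric transfer hydrogenation (Noyori–Ikariya type) with RuCl[(R,R)-TsDPEN](p-cymene) in HCO2H/Et3N at rt. This reagent reads the aryl/alkyl difference of the ketone and not the neighbouring stereocentres, and the medium is not basic. No new compound is made (F0).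

Step 7. What may go wrong: further hydrogenolysis of the benzylic C–OH, which is activated by the para-oxygenated ring, during debenzylation. Fallback with the order of the last two steps exchanged: 9 is debenzylated first (H2, Pd/C, EtOAc), when no benzylic carbinol is present, to (3S,4S)-3-hydroxy-4-(4-hydroxy-3-methoxybenzoyl)-3-[(4-hydroxy-3-methoxyphenyl)methyl]oxolan-2-one F6. The zinc borohydride reduction of step 6, with extra hydride for the two phenols, is then run last and gives 11 directly.

**Further compounds**
F1 | step 5 | rac-1-[4-(benzyloxy)-3-methoxyphenyl]propane-1,3-diol | OCCC(O)c1ccc(OCc2ccccc2)c(OC)c1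
F2 | step 5 | 1-[4-(benzyloxy)-3-methoxyphenyl]-3-hydroxypropan-1-one | OCCC(=O)c1ccc(OCc2ccccc2)c(OC)c1
F3 | step 5 | (Z)-1-[4-(benzyloxy)-3-methoxyphenyl]-1,3-bis(trimethylsilyloxy)prop-1-ene | C[Si](C)(C)OC/C=C(\O[Si](C)(C)C)c1ccc(OCc2ccccc2)c(OC)c1
F4 | step 5 | methyl 3-[4-(benzyloxy)-3-methoxyphenyl]-2-oxopropanoate | COC(=O)C(=O)Cc1ccc(OCc2ccccc2)c(OC)c1
F5 | step 5 | methyl (2S)-2-{[4-(benzyloxy)-3-methoxyphenyl]methyl}-4-[4-(benzyloxy)-3-methoxyphenyl]-4-oxo-2-(trimethylsilyloxy)-3-[(trimethylsilyloxy)methyl]butanoate (C3 epimers, both converge on 9) | COc1cc(C[C@@](O[Si](C)(C)C)(C(=O)OC)C(CO[Si](C)(C)C)C(=O)c2ccc(OCc3ccccc3)c(OC)c2)ccc1OCc1ccccc1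
F0 | step 6 | none | none
F6 | step 7 | (3S,4S)-3-hydroxy-4-(4-hydroxy-3-methoxybenzoyl)-3-[(4-hydroxy-3-methoxyphenyl)methyl]oxolan-2-one | COc1cc(C[C@@]2(O)C(=O)OC[C@@H]2C(=O)c2ccc(O)c(OC)c2)ccc1O
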